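## Structural features

The target is a linear C15 chain folded once into a single tetrahydropyran whose oxygen bridges C6 and C10; C6 carries a (Z)-pent-2-en-4-ynyl arm (C1–C5) and C10 an (E)-3-bromopent-2-enyl arm (C11–C15). The ring holds four stereocentres in two adjacent pairs, C6 (R)/C7 (S, chlorine) and C9 (S, bromine)/C10 (R), separated by the C8 methylene. The two arms are trans across the ring oxygen, each halogen is trans to the arm on its neighbouring carbon and the two halogens are trans to each other, so that in either chair one arm and one halogen are axial. Fragile groups are the secondary halides β to the ring oxygen (elimination, participation of the ring oxygen), the skipped Z-enyne with its terminal alkyne, and the trisubstituted vinyl bromide, whose regiochemistry and geometry cannot be corrected once made. The real difficulty is to place two different halogens with defined configuration on a nearly C2-symmetric ring core that offers no symmetry-breaking handle, and to secure the 2,6-trans arrangement. The key step exploits the fact that the ring atoms O–C10–C9–C8–C7–C6 coincide with the carbinol oxygen and carbon of a 2-furyl carbinol followed by furan C2 to C5. Oxidative ring expansion therefore turns the flat furan into a pyranone with a ketone at C9, an enone at C7=C8 and a hemiacetal at C6, with C10 already stereodefined.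

## Logic of the disconnections

**26 to 25.** The C1–H bond is replaced by C1–Si. The silyl cap shields the acidic alkyne terminus and is also the group that makes a Z-selective enyne olefination possible. Nothing is simplified in the skeleton. The forward demand is a fluoride desilylation that does not trigger elimination at C7 or C9.

**25 to 24.** The C7–Cl bond is cut and replaced by a C7–O bond of opposite configuration. A chloride trans to the C6 arm arises by SN2 from an alcohol cis to that arm, which is what a tether from C6 can deliver. The forward step must invert cleanly, without elimination or participation of the ring oxygen.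

**24 to 20 and 21.** The C3=C4 double bond is cut. The C4 aldehyde and the C7 hydroxyl are stored together as a lactol, so that the olefination releases exactly the hydroxyl that is chlorinated next, and no protecting group is needed. The forward step must be Z-selective and must tolerate two bromides.

**20 to 19.** The lactol is traced to the lactone by a change of oxidation level at C4. The reduction must stop at the lactol.

**19 to 17.** The C13–Br and C12–H bonds are removed, which gives back the C12≡C13 alkyne. The E geometry corresponds to syn addition of H and Br. The step is placed after the C9 bromide is in (no free hydroxyl to consume Cp2Zr(H)Cl) and before the enyne exists (no second alkyne). The forward step must put the metal on C13.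

**17 to 16.** The C9–Br bond is cut to a C9–O bond of opposite configuration. Bromide trans to the C10 arm requires an alcohol cis to it. With the C10 arm equatorial, that alcohol is axial, the favourable geometry for SN2.

**16 to 15.** The C9–H bond is removed, returning the C9 ketone that the key step supplies. The forward reduction must deliver hydride along the equatorial trajectory so that the hydroxyl ends cis to the C10 arm.

**15 to 13 (through 14).** The O–C7 bond of the lactone is cut. C7 is the β-carbon of the enone, and a carboxyl tethered at C6 can only reach it on the face of that tether, so C7–O is formed cis to C5 and C7 is distinguished from C9. One ring and one stereocentre disappear. The forward step needs the conjugate addition equilibrium to lie on the closed side.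

**13 to 9 and 12; 12 to 10.** The C5–C6 bond is cut at the acetal carbon, whose ionisation gives an oxocarbenium ion. The forward step must add the two-carbon ester unit trans to the C10 arm. Compound 12 goes back to 10 by cutting its O–Si bond.

**9 to 8.** The anomeric O–acetyl bond is cut. The acetate is only the leaving group for the preceding disconnection.

**8 to 6 (key).** The O–C6 bond is cut and C6–C9 are returned to a furan. A ring, a ketone, an enone and a hemiacetal collapse into one heteroarene bearing a single stereocentre. The carbinol is used free and unprotected, with the complete C11–C15 chain present as the alkyne. The alkyne, not the bromoalkene, is carried through the oxidation. The forward step must oxidise the furan in preference to the alkyne and leave C10 untouched.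

**6 to 3 and 4.** The C10–C11 bond is cut. This joins the C6–C10 piece to the C11–C15 piece and creates the only stereocentre that depends on a catalyst. The forward step must react through the allenyl terminus (homopropargyl, not allenyl, product) and must control the aldehyde face.

**3 to 2 to 1.** The C–Sn bond is cut back to a propargylic sulfonate and then to the alcohol. The forward step must proceed by SN2′ attack.

## Other disconnections considered

Alternative 1: The cut removes both exocyclic C–C bonds at the acetal carbons, C10–C11 and C5–C6, and leads back to a ring that already carries both halogens, (3S,5S)-3-bromo-5-chloro-6-methoxytetrahydro-2H-pyran-2-yl acetate A2. In the forward key step one boron trifluoride-type Lewis acid would ionise the acetate of A2 first, assisted by the neighbouring bromine, and the cation would be captured at C10 by the allenyl tin reagent 3. The methyl acetal would then ionise and accept an allyl group from silicon at C6, which would give (2R,3S,5S,6R)-6-allyl-3-bromo-5-chloro-2-(pent-2-yn-1-yl)tetrahydro-2H-pyran A1. In its favour, the halogens are never introduced by SN2 on a crowded ring carbon, which is better than steps 10 and 14 of the chosen plan. Two C–C bonds form in one flask, which is better in step economy at that stage, and each nucleophile should enter trans to its neighbouring halogen, which gives both 1,2-trans relationships and with them the 2,6-trans ring. Against it here, A2 must be supplied as a single enantiomer with two different halogens anti to each other, and no short asymmetric access to such a differentiated dihaloglutaraldehyde is evident. The order of the two ionisations rests on rate differences between an acetate and a methyl acetal next to destabilising halogens, a bridging halonium ion can scramble configuration, and the allyl group of A1 must still be cleaved and olefinated in the presence of the internal alkyne. In comparison, both plans rely on oxocarbenium capture for the bonds at the ring, and both meet the same regiochemical question when the alkyne becomes the bromoalkene, so they are equal on these points. The chosen plan derives all four ring centres from one catalyst-set carbinol made from two cheap materials, whereas Alternative 1 moves the stereochemical problem into A2.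

Alternative 2: The cut is a retro-hetero-Diels–Alder across O–C10 and C8–C9, which gives acrolein A4 as the 1-oxadiene and (Z)-1-bromo-2-ethoxyethene A5 as the dienophile. In the forward key step the chromium chloride complex Cr(L)Cl (trivalent chromium, L being a chiral tridentate Schiff-base dianion built from an aminoindanol and a salicylaldehyde) would unite A4 and A5 by inverse-electron-demand cycloaddition and give (2R,3S)-3-bromo-2-ethoxy-3,4-dihydro-2H-pyran A3. In its favour, the ring and the C9–Br stereocentre come from one catalytic step on two very small building blocks. This is better than the chosen plan in early step economy and avoids the invertive bromination of step 10, and the C10 acetal of A3 is set up for bromine-assisted, trans-selective propargylation. Against it here, A4 has no β-substituent and polymerises readily, and A5 is a halogen-bearing, less electron-rich vinyl ether, so the pair lies at the edge of what this catalysis is known to handle and rate, endo selectivity and enantioselectivity are uncertain. After A3, C6 and C7 are an unsubstituted enol ether, and chlorine at C7 and the chain at C6 would have to be introduced under control of the remote C9/C10 centres, which is weak 1,3-induction. In comparison, the chosen plan sets C7 by a tether and C6 by attack next to the resident C10 arm, both short-range effects. It is longer, but each ring centre has a clear controlling element. Alternative 2 is the better plan for C9 and the weaker one for C6 and C7.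

Alternative 3: The cut removes O–C10 and C9–Br and reconnects O–C9, which gives the tetrahydrofuran carbinol (1S)-1-[(2R,4S,5R)-4-chloro-5-[3-(triisopropylsilyl)prop-2-yn-1-yl]tetrahydrofuran-2-yl]hex-3-yn-1-ol A7. In the forward key step, triflation of the C10 hydroxyl of A7 would let the ring oxygen displace the sulfonate to give the bicyclic epoxonium ion A8. A soluble bromide salt would then open A8 at C9 to give (2R,3S,5S,6R)-3-bromo-5-chloro-2-(pent-2-yn-1-yl)-6-[3-(triisopropylsilyl)prop-2-yn-1-yl]tetrahydro-2H-pyran A6. In its favour, the double inversion is stereospecific at C9 and C10. Bromide enters without a direct SN2 on a ring carbon with anti-periplanar hydrogens, which is better than step 10 of the chosen plan with respect to elimination, and 2,5-disubstituted tetrahydrofurans are accessible. Against it here, A8 can also be opened at C10, which returns a tetrahydrofuran with an exocyclic bromide, and the preference for ring expansion is not assured. A7 needs four stereocentres, including the C7 chloride, so the chlorination problem is only moved to an earlier stage. A6 carries two alkynes that must be told apart, and its three-carbon silylpropynyl arm still lacks C1 and C2 and needs a cis reduction. In comparison, both plans end with the same alkyne-to-bromoalkene conversion (equal). Alternative 3 has the more elegant bromide delivery. The chosen plan has the simpler precursor and the shorter, more predictable end game for the enyne.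

Key step: step 4

Remark on the chemistry: the sense of induction in step 3 is assumed to follow the analogous BINOL–Ti(OiPr)4-catalysed allylation of aromatic aldehydes, where the R ligand gives the R carbinol. The open intermediate of step 4 is formulated as the 4-oxo-2-enal 7.

## Route

Step 1
Reactants: 1 pent-2-yn-1-ol
Product: 2 pent-2-yn-1-yl methanesulfonate
Conditions: MsCl, Et3N, CH2Cl2, 0 °C
Reagents that add atoms: methanesulfonyl chloride, CS(=O)(=O)Cl
Why: Sulfonylation of a primary propargylic alcohol; it installs the leaving group for the SN2′ step.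

Step 2
Reactants: 2 pent-2-yn-1-yl methanesulfonate
Product: 3 tributyl(penta-1,2-dien-3-yl)stannane
Conditions: Bu3SnH, LiN(iPr)2, THF, 0 °C; CuBr·SMe2, −78 °C; then 2, −78 °C
Reagents that add atoms: tributyltin hydride, CCCC[SnH](CCCC)CCCC
Why: SN2′ displacement of a propargylic mesylate by Bu3SnCu, an established route to allenylstannanes; tin is delivered to the ethyl-bearing alkyne carbon and the CH2 terminus becomes the allene end.

Step 3
Reactants: 3 tributyl(penta-1,2-dien-3-yl)stannane; 4 furfural
Product: 6 (1R)-1-(furan-2-yl)hex-3-yn-1-ol, via stannyl ether 5 (not isolated)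
Conditions: (R)-BINOL (20 mol %), Ti(OiPr)4 (10 mol %), 4 Å MS, CH2Cl2, −20 °C; aq. NaHCO3
Reagents that add atoms: none
Why: BINOL–Ti(OiPr)4-catalysed asymmetric propargylation of an aldehyde with an allenylstannane (SE2′ at the CH2 terminus, forming C10–C11 and the homopropargylic alcohol). The chiral Lewis acid formed from (R)-BINOL and Ti(OiPr)4 shields one face of the bound aldehyde and sets C10 as R; the tin ether 5 is hydrolysed on work-up.

Step 4
Reactants: 6 (1R)-1-(furan-2-yl)hex-3-yn-1-ol
Product: 8 (2R)-6-hydroxy-2-(pent-2-yn-1-yl)-2H-pyran-3(6H)-one (anomeric mixture), via keto-enal 7 (not isolated)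
Conditions: NBS (1.05 equiv), NaHCO3, THF–H2O (4:1), 0 °C
Reagents that add atoms: water, O
Why: NBS delivers electrophilic bromine to furan C5 (the future C6), water adds to the resulting oxocarbenium ion, and loss of bromide opens the dihydrofuran to the (Z)-keto-enal 7. The C10 hydroxyl then adds to the C6 aldehyde in a 6-exo-trig hemiacetalisation, which forms the O–C6 bond and the only ring made here. This is the Achmatowicz oxidative ring expansion of a furfuryl alcohol, a long-established reaction type. No stereocentre of the target is created: C10 keeps the configuration from step 3 because none of its bonds is touched, and the hemiacetal carbon forms as an anomeric mixture that step 7 ionises. The step needs oxidation of the furan in preference to the dialkyl alkyne, which the far higher nucleophilicity of the heteroarene secures with one equivalent of oxidant at 0 °C. It also needs the new C9 ketone not to enolise towards C10; the NaHCO3 buffer removes the HBr that would catalyse this, and 8 is used without storage.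

Step 5
Reactants: 8 (2R)-6-hydroxy-2-(pent-2-yn-1-yl)-2H-pyran-3(6H)-one
Product: 9 (6R)-5-oxo-6-(pent-2-yn-1-yl)-5,6-dihydro-2H-pyran-2-yl acetate (anomeric mixture)
Conditions: Ac2O, pyridine, DMAP (cat.), CH2Cl2, 0 °C
Reagents that add atoms: acetic anhydride, CC(=O)OC(C)=O
Why: O-Acylation of the hemiacetal, the standard activation of such pyranones; the anomeric configuration is irrelevant because both anomers give the same cation.

Step 6
Reactants: 10 tert-butyl acetate
Product: 12 tert-butyl{[1-(tert-butoxy)ethenyl]oxy}dimethylsilane, via lithium enolate 11 (not isolated)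
Conditions: LiN(iPr)2, THF, −78 °C; TBSCl, DMPU, −78 °C to rt
Reagents that add atoms: tert-butyldimethylsilyl chloride, CC(C)(C)[Si](C)(C)Cl
Why: O-Silylation of an ester enolate, the usual preparation of a silyl ketene acetal.

Step 7
Reactants: 9 (6R)-5-oxo-6-(pent-2-yn-1-yl)-5,6-dihydro-2H-pyran-2-yl acetate; 12 tert-butyl{[1-(tert-butoxy)ethenyl]oxy}dimethylsilane
Product: 13 tert-butyl 2-[(2R,6R)-5-oxo-6-(pent-2-yn-1-yl)-5,6-dihydro-2H-pyran-2-yl]acetate
Conditions: TBSOTf (10 mol %), CH2Cl2, −78 °C
Reagents that add atoms: none
Why: Mukaiyama-type C-glycosylation: the silyl triflate ionises the anomeric acetate and the ketene acetal adds to C6 of the oxocarbenium ion, forming C5–C6. Attack occurs axially on the half-chair that keeps the C10 arm pseudo-equatorial, that is anti to this arm, which sets C6 as R (2,6-trans).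

Step 8
Reactants: 13 tert-butyl 2-[(2R,6R)-5-oxo-6-(pent-2-yn-1-yl)-5,6-dihydro-2H-pyran-2-yl]acetate
Product: 15 (3aR,5R,7aR)-5-(pent-2-yn-1-yl)tetrahydro-2H-furo[3,2-b]pyran-2,6(3H)-dione, via carboxylic acid 14 (not isolated)
Conditions: TFA–CH2Cl2 (1:4), 0 °C to rt; then TsOH·H2O (cat.), toluene, rt
Reagents that add atoms: none
Why: Acidolysis of the tert-butyl ester gives acid 14, whose carboxyl adds to C7 of the protonated enone in a 5-exo-trig intramolecular oxa-Michael lactonisation. The two-atom tether can reach C7 only on the face that carries C5, so the γ-lactone is cis-fused and the new C7–O bond is cis to the C6 arm.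

Step 9
Reactants: 15 (3aR,5R,7aR)-5-(pent-2-yn-1-yl)tetrahydro-2H-furo[3,2-b]pyran-2,6(3H)-dione
Product: 16 (3aR,5R,6R,7aR)-6-hydroxy-5-(pent-2-yn-1-yl)hexahydro-2H-furo[3,2-b]pyran-2-one
Conditions: LiBH(s-Bu)3 (1.1 equiv), THF, −78 °C; pH 7 buffer
Reagents that add atoms: none
Why: 1,2-Reduction of an α-substituted cyclic ketone by a bulky trialkylborohydride, which attacks along the equatorial trajectory of the chair with the C10 arm equatorial. The C9 hydroxyl therefore ends axial and cis to the C10 arm (C9 R); the lactone is not touched at this temperature.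

Step 10
Reactants: 16 (3aR,5R,6R,7aR)-6-hydroxy-5-(pent-2-yn-1-yl)hexahydro-2H-furo[3,2-b]pyran-2-one
Product: 17 (3aR,5R,6S,7aR)-6-bromo-5-(pent-2-yn-1-yl)hexahydro-2H-furo[3,2-b]pyran-2-one
Conditions: CBr4, P(n-Oct)3, toluene, 70 °C
Reagents that add atoms: carbon tetrabromide, BrC(Br)(Br)Br
Why: Appel-type bromination: the axial alkoxyphosphonium group is displaced by bromide in an SN2 reaction with inversion, giving the equatorial bromide trans to the C10 arm (C9 S). An axial leaving group is not anti-periplanar to the C10–O bond, so participation of the ring oxygen is not available, and the non-basic medium limits elimination.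

Step 11
Reactants: 17 (3aR,5R,6S,7aR)-6-bromo-5-(pent-2-yn-1-yl)hexahydro-2H-furo[3,2-b]pyran-2-one
Product: 19 (3aR,5R,6S,7aR)-6-bromo-5-[(2E)-3-bromopent-2-en-1-yl]hexahydro-2H-furo[3,2-b]pyran-2-one, via alkenylzirconocene chloride 18 (not isolated)
Conditions: Cp2Zr(H)Cl (1.5 equiv), THF, rt; then NBS, 0 °C
Reagents that add atoms: N-bromosuccinimide, O=C1CCC(=O)N1Br
Why: Syn hydrozirconation of the internal alkyne; with a slight excess of hydride the metal equilibrates to the less hindered C13 (ethyl side) and H sits on C12. Bromodezirconation with NBS proceeds with retention, so H and Br are cis and the alkene is E. At this stage there is no free hydroxyl, ketone, or second alkyne to compete.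

Step 12
Reactants: 19 (3aR,5R,6S,7aR)-6-bromo-5-[(2E)-3-bromopent-2-en-1-yl]hexahydro-2H-furo[3,2-b]pyran-2-one
Product: 20 (3aR,5R,6S,7aR)-6-bromo-5-[(2E)-3-bromopent-2-en-1-yl]hexahydro-2H-furo[3,2-b]pyran-2-ol (anomeric mixture)
Conditions: iBu2AlH (1.1 equiv), CH2Cl2, −78 °C; aq. KNaC4H4O6 (potassium sodium tartrate)
Reagents that add atoms: none
Why: Partial reduction of a γ-lactone to the lactol; the tetrahedral O–Al(iBu)2 hemiacetal is stable at −78 °C and both bromides are inert.

Step 13
Reactants: 20 (3aR,5R,6S,7aR)-6-bromo-5-[(2E)-3-bromopent-2-en-1-yl]hexahydro-2H-furo[3,2-b]pyran-2-ol; 21 1,3-bis(triisopropylsilyl)propyne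
Product: 24 (2R,3R,5S,6R)-5-bromo-6-[(2E)-3-bromopent-2-en-1-yl]-2-[(2Z)-5-(triisopropylsilyl)pent-2-en-4-yn-1-yl]tetrahydro-2H-pyran-3-ol, via lithiated propyne 22 (not isolated), via silyl alkoxide adduct 23 (not isolated)
Conditions: 21 (3 equiv), n-BuLi (3 equiv), THF, −78 °C; then 20, −78 to 0 °C
Reagents that add atoms: none
Why: Peterson olefination: the lactol opens as its lithium alkoxide to the C4 aldehyde, the silyl-stabilised propargylic anion 22 adds, and syn elimination of silanolate from adduct 23 forms C3=C4. The two bulky silyl groups bias the addition towards the diastereomer that eliminates to the Z-enyne, and the C7 hydroxyl is released in the same operation.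

Step 14
Reactants: 24 (2R,3R,5S,6R)-5-bromo-6-[(2E)-3-bromopent-2-en-1-yl]-2-[(2Z)-5-(triisopropylsilyl)pent-2-en-4-yn-1-yl]tetrahydro-2H-pyran-3-ol
Product: 25 (2R,3S,5S,6R)-3-bromo-2-[(2E)-3-bromopent-2-en-1-yl]-5-chloro-6-[(2Z)-5-(triisopropylsilyl)pent-2-en-4-yn-1-yl]tetrahydro-2H-pyran
Conditions: CCl4, P(n-Oct)3, toluene, 80 °C
Reagents that add atoms: carbon tetrachloride, ClC(Cl)(Cl)Cl
Why: Appel-type chlorination of a secondary alcohol; chloride displaces the alkoxyphosphonium group from the face opposite the C6 arm with inversion, giving C7 S with chlorine trans to that arm.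

Step 15
Reactants: 25 (2R,3S,5S,6R)-3-bromo-2-[(2E)-3-bromopent-2-en-1-yl]-5-chloro-6-[(2Z)-5-(triisopropylsilyl)pent-2-en-4-yn-1-yl]tetrahydro-2H-pyran
Product: 26 (2R,3S,5S,6R)-3-bromo-2-[(2E)-3-bromopent-2-en-1-yl]-5-chloro-6-[(2Z)-pent-2-en-4-yn-1-yl]tetrahydro-2H-pyran
Conditions: Bu4NF, THF, 0 °C
Reagents that add atoms: none
Why: Fluoride-induced protodesilylation of the silylalkyne (cleavage of the C(sp)–Si bond); at 0 °C and with short contact the secondary halides and the vinyl bromide should not eliminate.

## Compound list

1 | pent-2-yn-1-ol | CCC#CCO | starting material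
2 | pent-2-yn-1-yl methanesulfonate | CCC#CCOS(C)(=O)=O | intermediate
3 | tributyl(penta-1,2-dien-3-yl)stannane | CCCC[Sn](CCCC)(CCCC)C(CC)=C=C | intermediate
4 | furfural (furan-2-carbaldehyde) | O=Cc1ccco1 | starting material
5 | tributyl{[(1R)-1-(furan-2-yl)hex-3-yn-1-yl]oxy}stannane | CCCC[Sn](CCCC)(CCCC)O[C@H](CC#CCC)c1ccco1 | intermediate (not isolated)
6 | (1R)-1-(furan-2-yl)hex-3-yn-1-ol | O[C@H](CC#CCC)c1ccco1 | intermediate
7 | (2Z,5R)-5-hydroxy-4-oxodec-2-en-7-ynal | O=C/C=C\C(=O)[C@H](O)CC#CCC | intermediate (not isolated)
8 | (2R)-6-hydroxy-2-(pent-2-yn-1-yl)-2H-pyran-3(6H)-one, anomeric mixture | OC1O[C@H](CC#CCC)C(=O)C=C1 | intermediate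
9 | (6R)-5-oxo-6-(pent-2-yn-1-yl)-5,6-dihydro-2H-pyran-2-yl acetate, anomeric mixture | CC(=O)OC1O[C@H](CC#CCC)C(=O)C=C1 | intermediate
10 | tert-butyl acetate | CC(=O)OC(C)(C)C | starting material
11 | lithium 1-(tert-butoxy)ethen-1-olate | [Li]OC(=C)OC(C)(C)C | intermediate (not isolated)
12 | tert-butyl{[1-(tert-butoxy)ethenyl]oxy}dimethylsilane | C=C(OC(C)(C)C)O[Si](C)(C)C(C)(C)C | intermediate
13 | tert-butyl 2-[(2R,6R)-5-oxo-6-(pent-2-yn-1-yl)-5,6-dihydro-2H-pyran-2-yl]acetate | CC(C)(C)OC(=O)C[C@H]1O[C@H](CC#CCC)C(=O)C=C1 | intermediate
14 | 2-[(2R,6R)-5-oxo-6-(pent-2-yn-1-yl)-5,6-dihydro-2H-pyran-2-yl]acetic acid | OC(=O)C[C@H]1O[C@H](CC#CCC)C(=O)C=C1 | intermediate (not isolated)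
15 | (3aR,5R,7aR)-5-(pent-2-yn-1-yl)tetrahydro-2H-furo[3,2-b]pyran-2,6(3H)-dione (cis-fused keto lactone) | O=C1C[C@H]2O[C@H](CC#CCC)C(=O)C[C@H]2O1 | intermediate
16 | (3aR,5R,6R,7aR)-6-hydroxy-5-(pent-2-yn-1-yl)hexahydro-2H-furo[3,2-b]pyran-2-one (C9 hydroxyl cis to the C10 arm) | O=C1C[C@H]2O[C@H](CC#CCC)[C@H](O)C[C@H]2O1 | intermediate
17 | (3aR,5R,6S,7aR)-6-bromo-5-(pent-2-yn-1-yl)hexahydro-2H-furo[3,2-b]pyran-2-one | O=C1C[C@H]2O[C@H](CC#CCC)[C@@H](Br)C[C@H]2O1 | intermediate
18 | chlorobis(cyclopentadienyl){(2E)-1-[(3aR,5R,6S,7aR)-6-bromo-2-oxohexahydro-2H-furo[3,2-b]pyran-5-yl]pent-2-en-3-yl}zirconium | O=C1C[C@H]2O[C@H](C/C=C(/[Zr](Cl)(C3C=CC=C3)C3C=CC=C3)CC)[C@@H](Br)C[C@H]2O1 | intermediate (not isolated)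
19 | (3aR,5R,6S,7aR)-6-bromo-5-[(2E)-3-bromopent-2-en-1-yl]hexahydro-2H-furo[3,2-b]pyran-2-one | O=C1C[C@H]2O[C@H](C/C=C(/Br)CC)[C@@H](Br)C[C@H]2O1 | intermediate
20 | (3aR,5R,6S,7aR)-6-bromo-5-[(2E)-3-bromopent-2-en-1-yl]hexahydro-2H-furo[3,2-b]pyran-2-ol, anomeric mixture | OC1C[C@H]2O[C@H](C/C=C(/Br)CC)[C@@H](Br)C[C@H]2O1 | intermediate
21 | 1,3-bis(triisopropylsilyl)propyne | CC(C)[Si](C(C)C)(C(C)C)CC#C[Si](C(C)C)(C(C)C)C(C)C | starting material
22 | [1,3-bis(triisopropylsilyl)prop-2-yn-1-yl]lithium | [Li]C(C#C[Si](C(C)C)(C(C)C)C(C)C)[Si](C(C)C)(C(C)C)C(C)C | intermediate (not isolated)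
23 | dilithium alkoxide of 1-[(2R,3R,5S,6R)-5-bromo-6-[(2E)-3-bromopent-2-en-1-yl]-3-hydroxytetrahydro-2H-pyran-2-yl]-3,5-bis(triisopropylsilyl)pent-4-yn-2-ol (the two new chain carbons undefined) | CC(C)[Si](C(C)C)(C(C)C)C#CC([Si](C(C)C)(C(C)C)C(C)C)C(O[Li])C[C@H]1O[C@H](C/C=C(/Br)CC)[C@@H](Br)C[C@H]1O[Li] | intermediate (not isolated)
24 | (2R,3R,5S,6R)-5-bromo-6-[(2E)-3-bromopent-2-en-1-yl]-2-[(2Z)-5-(triisopropylsilyl)pent-2-en-4-yn-1-yl]tetrahydro-2H-pyran-3-ol | CC(C)[Si](C(C)C)(C(C)C)C#C/C=C\C[C@H]1O[C@H](C/C=C(/Br)CC)[C@@H](Br)C[C@H]1O | intermediate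
25 | (2R,3S,5S,6R)-3-bromo-2-[(2E)-3-bromopent-2-en-1-yl]-5-chloro-6-[(2Z)-5-(triisopropylsilyl)pent-2-en-4-yn-1-yl]tetrahydro-2H-pyran | CC(C)[Si](C(C)C)(C(C)C)C#C/C=C\C[C@H]1O[C@H](C/C=C(/Br)CC)[C@@H](Br)C[C@@H]1Cl | intermediate
26 | (2R,3S,5S,6R)-3-bromo-2-[(2E)-3-bromopent-2-en-1-yl]-5-chloro-6-[(2Z)-pent-2-en-4-yn-1-yl]tetrahydro-2H-pyran | C#C/C=C\C[C@H]1O[C@H](C/C=C(/Br)CC)[C@@H](Br)C[C@@H]1Cl | target

## Step count and least certain steps

Total: 15 steps. Longest linear sequence: 14 steps (from 1 through steps 1 to 5 and 7 to 15); step 6 is a one-step side branch.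

**Step 4 (key step).** The most likely failure is over-oxidation: further bromination of the product enone or of the alkyne by excess electrophilic bromine. A second is acid-promoted enolisation of the new α-alkoxy ketone, which would erode the C10 configuration.
Fallback: a two-stage variant without electrophilic halogen. Starting from 6, anodic methoxylation in MeOH (Et4NOTs electrolyte) should give (1R)-1-(2,5-dimethoxy-2,5-dihydrofuran-2-yl)hex-3-yn-1-ol F1. Brief hydrolysis of F1 in dilute aqueous H2SO4–THF at 0 °C should then return to the route at 8.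

**Step 11.** The most likely failure is incomplete regiocontrol of the hydrozirconation. Only the difference between an ethyl group and a β-branched CH2 group steers the metal to C13, and weak coordination of zirconium to the ring oxygen would favour the wrong carbon. Slow reduction of the lactone by excess hydride is a second risk.
Fallback: starting from 17, hydrostannation with Bu3SnH and Pd(PPh3)4 (zerovalent palladium) in THF at 0 °C is also a syn addition, but it gives stable, chromatographable alkenylstannanes. The wanted isomer, (3aR,5R,6S,7aR)-6-bromo-5-[(2E)-3-(tributylstannyl)pent-2-en-1-yl]hexahydro-2H-furo[3,2-b]pyran-2-one F2, would be separated and then brominated with Br2 in CH2Cl2 at −78 °C with retention, returning to the route at 19. Regiocontrol in this variant also rests on sterics; its advantage is that purification happens before the bromine is introduced.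

**Step 8.** The most likely failure is an unfavourable or slowly established conjugate-addition equilibrium, because a β-acyloxy ketone can revert to enone and acid. Acid-catalysed enolisation towards C10 during prolonged exposure is a second risk.
Fallback: the C7 oxygen would be set by halolactonisation instead, starting from 13 and rejoining at 16, so that steps 8 and 9 are both replaced. Luche reduction of 13 (NaBH4, CeCl3·7H2O, MeOH, −78 °C) should give tert-butyl 2-[(2R,5S,6R)-5-hydroxy-6-(pent-2-yn-1-yl)-5,6-dihydro-2H-pyran-2-yl]acetate F3. Mitsunobu inversion (4-nitrobenzoic acid, PPh3, DIAD) should give (2R,3R,6R)-6-(2-tert-butoxy-2-oxoethyl)-2-(pent-2-yn-1-yl)-3,6-dihydro-2H-pyran-3-yl 4-nitrobenzoate F4, and methanolysis (K2CO3, MeOH, 0 °C) should give tert-butyl 2-[(2R,5R,6R)-5-hydroxy-6-(pent-2-yn-1-yl)-5,6-dihydro-2H-pyran-2-yl]acetate F5. Iodolactonisation of the tert-butyl ester (I2, MeCN, 0 °C) should give (3aR,5R,6S,7S,7aS)-6-hydroxy-7-iodo-5-(pent-2-yn-1-yl)hexahydro-2H-furo[3,2-b]pyran-2-one F6, with the carboxyl delivered to C7 on the face of its tether and iodine anti at C8. Radical deiodination (Bu3SnH, Et3B, air, toluene, 0 °C, at high Bu3SnH concentration so that hydrogen transfer outruns addition of the C8 radical to the alkyne) should then give 16.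

**Step 9.** The most likely failure is poor facial selectivity. The lactone ring lies on the face from which the hydride must come, and the alternative chair (C10 arm axial) would direct the reagent the other way.
Fallback: invert instead of relying on direct control. From 15, NaBH4 in MeOH at −40 °C (axial attack) should give (3aR,5R,6S,7aR)-6-hydroxy-5-(pent-2-yn-1-yl)hexahydro-2H-furo[3,2-b]pyran-2-one F7. Mitsunobu reaction with chloroacetic acid (PPh3, DIAD, toluene) should give (3aR,5R,6R,7aR)-2-oxo-5-(pent-2-yn-1-yl)hexahydro-2H-furo[3,2-b]pyran-6-yl 2-chloroacetate F8. Removal of the chloroacetyl group with thiourea and NaHCO3 in EtOH spares the lactone and returns to the route at 16.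

**Step 14.** The most likely failures are loss of stereochemical fidelity and elimination. The equatorial leaving group at C7 is anti-periplanar to the C6–O bond, so the ring oxygen can participate (retention or ring contraction), and the hot phosphine medium can promote loss of HX.
Fallback: separate activation from displacement. From 24, ClCH2SO2Cl and 2,6-lutidine in CH2Cl2 at 0 °C should give (2R,3R,5S,6R)-5-bromo-6-[(2E)-3-bromopent-2-en-1-yl]-2-[(2Z)-5-(triisopropylsilyl)pent-2-en-4-yn-1-yl]tetrahydro-2H-pyran-3-yl chloromethanesulfonate F9. Displacement with Bu4NCl in toluene at 40 °C, a milder and purely bimolecular substitution, returns to the route at 25.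

**Step 3.** The most likely failures are low enantioselectivity, because the substituted allenylstannane reacts slowly and the uncatalysed background pathway gains weight, and reaction through the wrong terminus of the tin reagent.
Fallback: resolution instead of asymmetric catalysis. From 3 and 4, BF3·OEt2 in CH2Cl2 at −78 °C should give racemic 1-(furan-2-yl)hex-3-yn-1-ol F10. Sharpless kinetic resolution (Ti(OiPr)4, L-(+)-diisopropyl tartrate, t-BuOOH, 4 Å MS, CH2Cl2, −20 °C) should consume the S enantiomer as (2S)-6-hydroxy-2-(pent-2-yn-1-yl)-2H-pyran-3(6H)-one F11 and leave the R carbinol, returning to the route at 6.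

## Further compounds

F1 | step 4 | (1R)-1-(2,5-dimethoxy-2,5-dihydrofuran-2-yl)hex-3-yn-1-ol | COC1C=CC(OC)(O1)[C@H](O)CC#CCC
F2 | step 11 | (3aR,5R,6S,7aR)-6-bromo-5-[(2E)-3-(tributylstannyl)pent-2-en-1-yl]hexahydro-2H-furo[3,2-b]pyran-2-one | O=C1C[C@H]2O[C@H](C/C=C(/[Sn](CCCC)(CCCC)CCCC)CC)[C@@H](Br)C[C@H]2O1
F3 | step 8 | tert-butyl 2-[(2R,5S,6R)-5-hydroxy-6-(pent-2-yn-1-yl)-5,6-dihydro-2H-pyran-2-yl]acetate | CC(C)(C)OC(=O)C[C@H]1O[C@H](CC#CCC)[C@@H](O)C=C1
F4 | step 8 | (2R,3R,6R)-6-(2-tert-butoxy-2-oxoethyl)-2-(pent-2-yn-1-yl)-3,6-dihydro-2H-pyran-3-yl 4-nitrobenzoate | CC(C)(C)OC(=O)C[C@H]1O[C@H](CC#CCC)[C@H](OC(=O)c2ccc(cc2)[N+](=O)[O-])C=C1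
F5 | step 8 | tert-butyl 2-[(2R,5R,6R)-5-hydroxy-6-(pent-2-yn-1-yl)-5,6-dihydro-2H-pyran-2-yl]acetate | CC(C)(C)OC(=O)C[C@H]1O[C@H](CC#CCC)[C@H](O)C=C1
F6 | step 8 | (3aR,5R,6S,7S,7aS)-6-hydroxy-7-iodo-5-(pent-2-yn-1-yl)hexahydro-2H-furo[3,2-b]pyran-2-one | O=C1C[C@H]2O[C@H](CC#CCC)[C@H](O)[C@H](I)[C@H]2O1
F7 | step 9 | (3aR,5R,6S,7aR)-6-hydroxy-5-(pent-2-yn-1-yl)hexahydro-2H-furo[3,2-b]pyran-2-one | O=C1C[C@H]2O[C@H](CC#CCC)[C@@H](O)C[C@H]2O1
F8 | step 9 | (3aR,5R,6R,7aR)-2-oxo-5-(pent-2-yn-1-yl)hexahydro-2H-furo[3,2-b]pyran-6-yl 2-chloroacetate | O=C1C[C@H]2O[C@H](CC#CCC)[C@H](OC(=O)CCl)C[C@H]2O1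
F9 | step 14 | (2R,3R,5S,6R)-5-bromo-6-[(2E)-3-bromopent-2-en-1-yl]-2-[(2Z)-5-(triisopropylsilyl)pent-2-en-4-yn-1-yl]tetrahydro-2H-pyran-3-yl chloromethanesulfonate | CC(C)[Si](C(C)C)(C(C)C)C#C/C=C\C[C@H]1O[C@H](C/C=C(/Br)CC)[C@@H](Br)C[C@H]1OS(=O)(=O)CCl
F10 | step 3 | racemic 1-(furan-2-yl)hex-3-yn-1-ol | OC(CC#CCC)c1ccco1
F11 | step 3 | (2S)-6-hydroxy-2-(pent-2-yn-1-yl)-2H-pyran-3(6H)-one | OC1O[C@@H](CC#CCC)C(=O)C=C1
A1 | alternative 1 | (2R,3S,5S,6R)-6-allyl-3-bromo-5-chloro-2-(pent-2-yn-1-yl)tetrahydro-2H-pyran | C=CC[C@H]1O[C@H](CC#CCC)[C@@H](Br)C[C@@H]1Cl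
A2 | alternative 1 | (3S,5S)-3-bromo-5-chloro-6-methoxytetrahydro-2H-pyran-2-yl acetate (both acetal carbons as anomeric mixtures) | COC1OC(OC(C)=O)[C@@H](Br)C[C@@H]1Cl
A3 | alternative 2 | (2R,3S)-3-bromo-2-ethoxy-3,4-dihydro-2H-pyran | C1=CC[C@H](Br)[C@H](OCC)O1
A4 | alternative 2 | acrolein | C=CC=O
A5 | alternative 2 | (Z)-1-bromo-2-ethoxyethene | Br/C=C\OCC
A6 | alternative 3 | (2R,3S,5S,6R)-3-bromo-5-chloro-2-(pent-2-yn-1-yl)-6-[3-(triisopropylsilyl)prop-2-yn-1-yl]tetrahydro-2H-pyran | CC(C)[Si](C(C)C)(C(C)C)C#CC[C@H]1O[C@H](CC#CCC)[C@@H](Br)C[C@@H]1Cl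
A7 | alternative 3 | (1S)-1-[(2R,4S,5R)-4-chloro-5-[3-(triisopropylsilyl)prop-2-yn-1-yl]tetrahydrofuran-2-yl]hex-3-yn-1-ol | CC(C)[Si](C(C)C)(C(C)C)C#CC[C@H]1O[C@@H]([C@@H](O)CC#CCC)C[C@@H]1Cl
A8 | alternative 3 | bicyclic epoxonium ion from A7 (oxygen bridging C6, C9 and C10) | CC(C)[Si](C(C)C)(C(C)C)C#CC[C@H]1[O+]2[C@H](CC#CCC)[C@H]2C[C@@H]1Cl
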